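**Plan**

- Retrosynthetic cuts, in order: the C15 acetate and C19 methyl ester; C8=C17 (Wittig); C4–C18 with removal of the C3 oxygen (reductive methylation); C9–C10 (ring B); C8–C9 (Nozaki–Hiyama–Kishi); C6–C7 (benzylic allylation); C10–C20 (Suzuki).
- Enabling feature: C10 is a quaternary, methyl-bearing carbon bonded to C1, C5 and C9. It is the para carbon of a 4-methylphenol ring A (C1–C5 and C10, oxygen on C3, ester C19 on C4) whose meta side chain C6–C7–C8–C9 ends at C9.
- Forward order: ring A is bought as a salicylate; the chain is joined at C6–C7 and then C8–C9; ring B closes by phenoxide para-C-alkylation (C9–C10). Ring A is then saturated, C4 made quaternary, C3 deoxygenated and C8 methylenated.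
- Stereochemistry: C13 comes from (S)-citronellol. The C9 carbinol (R) comes from a Sharpless kinetic resolution and is inverted in the SN2 ring closure, which relays it to C10. The C10 methyl then directs C5 (trans fusion) and C4 (axial ester) in the Li/NH3–MeI step; the equatorial C9 side chain is also the thermodynamic one.

Key step: step 12

Assumption: the target is read from its SMILES as the normal-series (4S,5R,9S,10R,13S)-15-acetoxylabd-8(17)-en-19-oic acid; labdane numbering is used for skeletal atoms, and the SMILES strings are authoritative for configuration.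

**Route**

Step 1
Reactants: 1 methyl 2-hydroxy-6-methylbenzoate
Product: 2 methyl 3-bromo-6-hydroxy-2-methylbenzoate
Conditions: NBS (1.0 equiv), MeCN, 0 °C → rt
Reagents that add atoms: N-bromosuccinimide, O=C1CCC(=O)N1Br
Why: Electrophilic aromatic bromination, in which the phenolic OH directs bromine para to itself (reinforced by the ortho methyl), the position next to the hydrogen-bonded OH being the slower site.

Step 2
Reactants: 2 methyl 3-bromo-6-hydroxy-2-methylbenzoate
Product: 3 methyl 3-bromo-6-(methoxymethoxy)-2-methylbenzoate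
Conditions: NaH, MOMCl, THF–DMF, 0 °C → rt
Reagents that add atoms: chloromethyl methyl ether, COCCl
Why: Williamson-type O-alkylation of the sodium phenoxide masks the acidic OH as a MOM acetal before the strong-base and organometallic steps.

Step 3
Reactants: 3 methyl 3-bromo-6-(methoxymethoxy)-2-methylbenzoate
Product: 4 methyl 6-(methoxymethoxy)-2,3-dimethylbenzoate
Conditions: MeB(OH)2, Pd(dppf)Cl2 (5 mol%), K2CO3, dioxane–H2O, 95 °C
Reagents that add atoms: methylboronic acid, CB(O)O
Why: Suzuki–Miyaura methylation of the aryl bromide installs the future C20 methyl; the ester and MOM ether are inert to Pd(0) and carbonate.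

Step 4
Reactants: 4 methyl 6-(methoxymethoxy)-2,3-dimethylbenzoate; 5 2,3-dibromopropene
Product: 7 methyl 2-(3-bromobut-3-en-1-yl)-6-(methoxymethoxy)-3-methylbenzoate, via benzylic lithium species 6 (not isolated)
Conditions: LDA (1.1 equiv), THF, −78 °C; then 5 (1.3 equiv), −78 → −30 °C
Reagents that add atoms: none
Why: Lateral lithiation occurs only at the methyl ortho to the ester (its anion is a vinylogous ester enolate), and SN2 or SN2′ allylation, which give the same product, forms C6–C7 and brings in C8 as an alkenyl bromide.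

Step 5
Reactants: 8 (S)-citronellol
Product: 9 (S)-citronellol triisopropylsilyl ether
Conditions: TIPSCl, imidazole, DMF, rt
Reagents that add atoms: triisopropylsilyl chloride, CC(C)[Si](Cl)(C(C)C)C(C)C
Why: Standard silylation of the primary alcohol; TIPS is chosen because it should survive the later TFA, Lewis-acid and Li/NH3 steps.

Step 6
Reactants: 9 (S)-citronellol triisopropylsilyl ether
Product: 11 (4S)-4-methyl-6-(triisopropylsilyloxy)hexanal, via ozonide 10 (not isolated)
Conditions: O3, CH2Cl2, −78 °C; then PPh3, −78 °C → rt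
Reagents that add atoms: ozone, [O-][O+]=O
Why: Ozonolysis with reductive work-up cleaves the trisubstituted alkene to the aldehyde whose carbon becomes C9, without touching the C13 stereocentre.

Step 7
Reactants: 7 methyl 2-(3-bromobut-3-en-1-yl)-6-(methoxymethoxy)-3-methylbenzoate; 11 (4S)-4-methyl-6-(triisopropylsilyloxy)hexanal
Product: 12 methyl 2-[(4RS,7S)-4-hydroxy-7-methyl-3-methylidene-9-(triisopropylsilyloxy)nonyl]-6-(methoxymethoxy)-3-methylbenzoate (about 1:1 mixture of epimers at the carbinol carbon C9)
Conditions: CrCl2 (4 equiv), NiCl2 (2 mol%), DMF, rt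
Reagents that add atoms: none
Why: Nozaki–Hiyama–Kishi coupling, in which the alkenylchromium(III) species adds chemoselectively to the aldehyde (ester, MOM and silyl ether tolerated) to form C8–C9; the remote C13 centre exerts no control, so both C9 epimers are expected.

Step 8
Reactants: 12 the epimer mixture from step 7
Product: 13 methyl 2-[(4R,7S)-4-hydroxy-7-methyl-3-methylidene-9-(triisopropylsilyloxy)nonyl]-6-(methoxymethoxy)-3-methylbenzoate
Conditions: Ti(OiPr)4 (0.15 equiv), L-(+)-DIPT (0.2 equiv), t-BuOOH (0.6 equiv), 4 Å MS, CH2Cl2, −20 °C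
Reagents that add atoms: none
Why: Sharpless kinetic resolution of the secondary allylic alcohol, in which L-(+)-tartrate epoxidises the (4S)-carbinol fast, so the required (4R)-epimer (C9) should be recovered in high purity once conversion passes about 55%.

Step 9
Reactants: 13 the (4R,7S)-allylic alcohol
Product: 15 methyl 2-[(4R,7S)-4-hydroxy-7-methyl-3-oxo-9-(triisopropylsilyloxy)nonyl]-6-(methoxymethoxy)-3-methylbenzoate, via ozonide 14 (not isolated)
Conditions: O3, CH2Cl2, −78 °C (Sudan Red 7B end-point); then PPh3, −78 °C → rt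
Reagents that add atoms: ozone, [O-][O+]=O
Why: Ozonolysis of the 1,1-disubstituted alkene unmasks the C8 ketone without breaking the C9–O bond; the ester-deactivated arene reacts far more slowly than the alkene and the dye marks the end-point.

Step 10
Reactants: 15 the α-hydroxy ketone
Product: 16 methyl 2-[(4R,7S)-4-(methanesulfonyloxy)-7-methyl-3-oxo-9-(triisopropylsilyloxy)nonyl]-6-(methoxymethoxy)-3-methylbenzoate
Conditions: Ms2O, pyridine, CH2Cl2, 0 °C
Reagents that add atoms: methanesulfonic anhydride, CS(=O)(=O)OS(C)(=O)=O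
Why: O-sulfonylation with retention (the C9–O bond is not broken); chloride-free Ms2O with the weak base pyridine avoids halide displacement and epimerisation of the reactive α-keto mesylate.

Step 11
Reactants: 16 the MOM-protected α-keto mesylate
Product: 17 methyl 6-hydroxy-2-[(4R,7S)-4-(methanesulfonyloxy)-7-methyl-3-oxo-9-(triisopropylsilyloxy)nonyl]-3-methylbenzoate
Conditions: TFA–CH2Cl2 (1:9), 0 °C; aq. NaHCO3 work-up
Reagents that add atoms: none
Why: Acid-catalysed cleavage of the aryl MOM acetal (assisted by the ortho ester) with a non-nucleophilic acid, under which the mesylate, the ketone and the primary TIPS ether should persist.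

Step 12
Reactants: 17 the phenolic α-keto mesylate
Product: 19 methyl (9R,10R,13S)-3,8-dioxo-15-(triisopropylsilyloxy)-17,18-dinorlabda-1,4-dien-19-oate, via potassium phenoxide 18 (not isolated)
Conditions: KOtBu (1.0 equiv), t-BuOH–THF (4:1), 0.005 M, 25 → 40 °C
Reagents that add atoms: none
Why: KOtBu (1 equiv) gives potassium phenoxide 18, whose para carbon C10 attacks C9 and expels mesylate in an intramolecular SN2 reaction (inversion at C9, the adjacent C8 carbonyl lowering the barrier), forming C9–C10 and a cross-conjugated dienone that cannot re-aromatise because C10 is quaternary. The closest known reaction type is the base-mediated intramolecular para-C-alkylation of phenoxides by sulfonates (aryl participation, Ar2-6 mode) that gives fused 4,4-disubstituted cyclohexa-2,5-dienones. Ring B (C5–C6–C7–C8–C9–C10) closes in the 6-exo-tet mode. The new stereocentre C10 is set by chirality transfer from the (R)-configured C9: in the chair-like transition state the C11 chain is equatorial and points away from the arene, whereas attack on the other π-face would place it over ring A, so the C10 methyl ends cis to the side chain, and C9 itself is defined by the inversion. The step needs para-C- rather than O- or ortho-C-alkylation: O-attack would require an eight-membered ring, the ortho carbon C4 carries the chelated ester and would give a non-conjugated linear dienone, and high dilution in t-BuOH suppresses intermolecular O-alkylation. It also needs the mesylate to keep its configuration until it reacts, which is secured by using exactly one equivalent of base, the phenoxide being too weak a base to enolise the ketone.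

Step 13
Reactants: 19 the bicyclic dienone
Product: 20 methyl (9R,10R,13S)-3,8-dioxo-15-(triisopropylsilyloxy)-17,18-dinorlabd-4-en-19-oate
Conditions: H2 (1 atm), RhCl(PPh3)3 (10 mol%), benzene–EtOH, rt
Reagents that add atoms: none
Why: Homogeneous hydrogenation with Wilkinson's catalyst reduces the disubstituted C1=C2 bond and leaves the tetrasubstituted, ester-bearing C4=C5 bond, as in the 1,4-dien-3-one to 4-en-3-one reduction of steroids.

Step 14
Reactants: 20 the enone diketone
Product: 21 methyl (9R,10R,13S)-8,8-(ethylenedioxy)-3-oxo-15-(triisopropylsilyloxy)-17,18-dinorlabd-4-en-19-oate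
Conditions: (TMSOCH2)2, TMSOTf (5 mol%), CH2Cl2, −78 → −20 °C
Reagents that add atoms: 1,2-bis(trimethylsilyloxy)ethane, C[Si](C)(C)OCCO[Si](C)(C)C
Why: Silyl-triflate-catalysed acetalisation (Noyori conditions) is kinetically selective for the saturated C8 ketone over the conjugated C3 carbonyl of the vinylogous β-keto ester, protecting C8 for the dissolving-metal step.

Step 15
Reactants: 21 the C8 ketal enone ester
Product: 23 methyl (4R,5R,9R,10S,13S)-8,8-(ethylenedioxy)-3-oxo-15-(triisopropylsilyloxy)-17-norlabdan-19-oate, via lithium enolate 22 (not isolated)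
Conditions: Li (2.1 equiv), t-BuOH (1.0 equiv), NH3(l)–THF, −78 °C; NH3 evaporated; MeI (5 equiv), THF–DMPU, −20 °C → rt
Reagents that add atoms: iodomethane, CI
Why: Dissolving-metal reductive alkylation, in which two-electron reduction of the enone ester and protonation of C5 on the α-face give the trans-fused β-keto-ester enolate, which MeI attacks at C4 anti to the axial C10 methyl, so the new methyl is α (C18) and the ester axial β (C19).

Step 16
Reactants: 23 the C3 keto ester
Product: 24 methyl (3S,4R,5R,9R,10S,13S)-8,8-(ethylenedioxy)-3-hydroxy-15-(triisopropylsilyloxy)-17-norlabdan-19-oate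
Conditions: NaBH4, MeOH–THF, 0 °C
Reagents that add atoms: none
Why: Borohydride reduction of the hindered C3 ketone by hydride delivery from the α-face (3β-alcohol expected; the centre is removed in step 18), with the hindered ester and the ketal inert.

Step 17
Reactants: 24 the 3β-alcohol
Product: 25 methyl (3S,4R,5R,9R,10S,13S)-8,8-(ethylenedioxy)-3-[(imidazol-1-ylcarbonothioyl)oxy]-15-(triisopropylsilyloxy)-17-norlabdan-19-oate
Conditions: 1,1′-thiocarbonyldiimidazole, DMAP (0.2 equiv), ClCH2CH2Cl, 70 °C
Reagents that add atoms: 1,1′-thiocarbonyldiimidazole, S=C(n1ccnc1)n1ccnc1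
Why: Acylation of the neopentyl-type secondary alcohol under neutral conditions gives the Barton–McCombie thiocarbonyl derivative without an alkoxide that could open the β-hydroxy ester by retro-aldol cleavage.

Step 18
Reactants: 25 the thiocarbonylimidazolide
Product: 26 methyl (4S,5R,9R,10S,13S)-8,8-(ethylenedioxy)-15-(triisopropylsilyloxy)-17-norlabdan-19-oate
Conditions: Bu3SnH, AIBN (0.2 equiv), toluene, 100 °C
Reagents that add atoms: none
Why: Barton–McCombie radical deoxygenation removes the C3 oxygen; the secondary C3 radical has no β-leaving group or nearby alkene and should simply be reduced by the stannane.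

Step 19
Reactants: 26 the deoxygenated ketal silyl ether
Product: 27 methyl (4S,5R,9R,10S,13S)-15-hydroxy-8-oxo-17-norlabdan-19-oate
Conditions: 3 M aq. HCl–THF (1:3), 45 °C
Reagents that add atoms: water, O
Why: Aqueous acid hydrolyses the dioxolane and the primary TIPS ether in one operation; C9, now α to the ketone, can only equilibrate toward the equatorial side chain that the target needs.

Step 20
Reactants: 27 the keto alcohol
Product: 28 methyl (4S,5R,9S,10R,13S)-15-hydroxylabd-8(17)-en-19-oate
Conditions: Ph3PCH3Br (4 equiv), KOtBu (3.8 equiv), THF, 0 °C → reflux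
Reagents that add atoms: methyltriphenylphosphonium bromide, C[P+](c1ccccc1)(c1ccccc1)c1ccccc1.[Br-]
Why: Wittig methylenation of the hindered C8 ketone with excess ylide, as practised on 8-oxo-17-norlabdanes; the free hydroxyl only consumes ylide and the hindered ester is untouched.

Step 21
Reactants: 28 the hydroxy methyl ester
Product: 29 (4S,5R,9S,10R,13S)-15-hydroxylabd-8(17)-en-19-oic acid
Conditions: NaSEt (5 equiv), DMF, 100 °C; then 1 M HCl to pH 3, 0 °C
Reagents that add atoms: none
Why: SN2 demethylation (thiolate attack on the O-methyl carbon) frees the acid where saponification of the axial neopentyl C19 ester would fail; the alkene and the hydroxyl are inert to thiolate.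

Step 22
Reactants: 29 the hydroxy acid
Product: 30 (4S,5R,9S,10R,13S)-15-acetoxylabd-8(17)-en-19-oic acid (target)
Conditions: Ac2O, pyridine, DMAP (cat.), CH2Cl2, 0 °C → rt; aqueous work-up
Reagents that add atoms: acetic anhydride, CC(=O)OC(C)=O
Why: DMAP-catalysed acetylation of the primary alcohol; any mixed anhydride of the hindered tertiary acid should be hydrolysed during aqueous work-up.

**Compound list**

1 | methyl 2-hydroxy-6-methylbenzoate | COC(=O)c1c(C)cccc1O | starting material
2 | methyl 3-bromo-6-hydroxy-2-methylbenzoate | COC(=O)c1c(C)c(Br)ccc1O | intermediate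
3 | methyl 3-bromo-6-(methoxymethoxy)-2-methylbenzoate | COCOc1ccc(Br)c(C)c1C(=O)OC | intermediate
4 | methyl 6-(methoxymethoxy)-2,3-dimethylbenzoate | COCOc1ccc(C)c(C)c1C(=O)OC | intermediate
5 | 2,3-dibromopropene | BrCC(Br)=C | starting material
6 | benzylic lithium species of 4 (lithiated at the 2-methyl group) | [Li]Cc1c(C)ccc(OCOC)c1C(=O)OC | intermediate (not isolated)
7 | methyl 2-(3-bromobut-3-en-1-yl)-6-(methoxymethoxy)-3-methylbenzoate | COCOc1ccc(C)c(CCC(Br)=C)c1C(=O)OC | intermediate
8 | (S)-citronellol | CC(C)=CCC[C@H](C)CCO | starting material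
9 | (S)-citronellol triisopropylsilyl ether | CC(C)=CCC[C@H](C)CCO[Si](C(C)C)(C(C)C)C(C)C | intermediate
10 | ozonide of 9 (1,2,4-trioxolane, ring carbon unassigned) | CC1(C)OOC(CC[C@H](C)CCO[Si](C(C)C)(C(C)C)C(C)C)O1 | intermediate (not isolated)
11 | (4S)-4-methyl-6-(triisopropylsilyloxy)hexanal | O=CCC[C@H](C)CCO[Si](C(C)C)(C(C)C)C(C)C | intermediate
12 | methyl 2-[(4RS,7S)-4-hydroxy-7-methyl-3-methylidene-9-(triisopropylsilyloxy)nonyl]-6-(methoxymethoxy)-3-methylbenzoate, C9 epimer mixture | COCOc1ccc(C)c(CCC(=C)C(O)CC[C@H](C)CCO[Si](C(C)C)(C(C)C)C(C)C)c1C(=O)OC | intermediate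
13 | (4R,7S)-epimer of 12 | COCOc1ccc(C)c(CCC(=C)[C@H](O)CC[C@H](C)CCO[Si](C(C)C)(C(C)C)C(C)C)c1C(=O)OC | intermediate
14 | ozonide of 13 (spiro-1,2,4-trioxolane at C8, ring carbon unassigned) | COCOc1ccc(C)c(CCC2(OCOO2)[C@H](O)CC[C@H](C)CCO[Si](C(C)C)(C(C)C)C(C)C)c1C(=O)OC | intermediate (not isolated)
15 | methyl 2-[(4R,7S)-4-hydroxy-7-methyl-3-oxo-9-(triisopropylsilyloxy)nonyl]-6-(methoxymethoxy)-3-methylbenzoate | COCOc1ccc(C)c(CCC(=O)[C@H](O)CC[C@H](C)CCO[Si](C(C)C)(C(C)C)C(C)C)c1C(=O)OC | intermediate
16 | methyl 2-[(4R,7S)-4-(methanesulfonyloxy)-7-methyl-3-oxo-9-(triisopropylsilyloxy)nonyl]-6-(methoxymethoxy)-3-methylbenzoate | COCOc1ccc(C)c(CCC(=O)[C@H](OS(C)(=O)=O)CC[C@H](C)CCO[Si](C(C)C)(C(C)C)C(C)C)c1C(=O)OC | intermediate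
17 | methyl 6-hydroxy-2-[(4R,7S)-4-(methanesulfonyloxy)-7-methyl-3-oxo-9-(triisopropylsilyloxy)nonyl]-3-methylbenzoate (key-step precursor) | COC(=O)c1c(O)ccc(C)c1CCC(=O)[C@H](OS(C)(=O)=O)CC[C@H](C)CCO[Si](C(C)C)(C(C)C)C(C)C | intermediate
18 | potassium phenoxide of 17 | COC(=O)c1c([O-])ccc(C)c1CCC(=O)[C@H](OS(C)(=O)=O)CC[C@H](C)CCO[Si](C(C)C)(C(C)C)C(C)C.[K+] | intermediate (not isolated)
19 | methyl (9R,10R,13S)-3,8-dioxo-15-(triisopropylsilyloxy)-17,18-dinorlabda-1,4-dien-19-oate (key-step product; C10 methyl cis to the C9 chain) | O=C1CCC2=C(C(=O)OC)C(=O)C=C[C@]2(C)[C@H]1CC[C@H](C)CCO[Si](C(C)C)(C(C)C)C(C)C | intermediate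
20 | methyl (9R,10R,13S)-3,8-dioxo-15-(triisopropylsilyloxy)-17,18-dinorlabd-4-en-19-oate | O=C1CCC2=C(C(=O)OC)C(=O)CC[C@]2(C)[C@H]1CC[C@H](C)CCO[Si](C(C)C)(C(C)C)C(C)C | intermediate
21 | methyl (9R,10R,13S)-8,8-(ethylenedioxy)-3-oxo-15-(triisopropylsilyloxy)-17,18-dinorlabd-4-en-19-oate | O1CCOC12CCC3=C(C(=O)OC)C(=O)CC[C@]3(C)[C@H]2CC[C@H](C)CCO[Si](C(C)C)(C(C)C)C(C)C | intermediate
22 | lithium C3 enolate of the trans-fused β-keto ester (5α-H) | O1CCOC12CC[C@@H]3[C@](C)(CCC(O[Li])=C3C(=O)OC)[C@H]2CC[C@H](C)CCO[Si](C(C)C)(C(C)C)C(C)C | intermediate (not isolated)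
23 | methyl (4R,5R,9R,10S,13S)-8,8-(ethylenedioxy)-3-oxo-15-(triisopropylsilyloxy)-17-norlabdan-19-oate (4α-methyl, 4β-ester, 5α-H) | O1CCOC12CC[C@@H]3[C@](C)(CCC(=O)[C@]3(C)C(=O)OC)[C@H]2CC[C@H](C)CCO[Si](C(C)C)(C(C)C)C(C)C | intermediate
24 | methyl (3S,4R,5R,9R,10S,13S)-8,8-(ethylenedioxy)-3-hydroxy-15-(triisopropylsilyloxy)-17-norlabdan-19-oate (3β-OH) | O1CCOC12CC[C@@H]3[C@](C)(CC[C@H](O)[C@]3(C)C(=O)OC)[C@H]2CC[C@H](C)CCO[Si](C(C)C)(C(C)C)C(C)C | intermediate
25 | 3β-O-(imidazol-1-ylcarbonothioyl) derivative of 24 | O1CCOC12CC[C@@H]3[C@](C)(CC[C@H](OC(=S)n4ccnc4)[C@]3(C)C(=O)OC)[C@H]2CC[C@H](C)CCO[Si](C(C)C)(C(C)C)C(C)C | intermediate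
26 | methyl (4S,5R,9R,10S,13S)-8,8-(ethylenedioxy)-15-(triisopropylsilyloxy)-17-norlabdan-19-oate | O1CCOC12CC[C@@H]3[C@](C)(CCC[C@]3(C)C(=O)OC)[C@H]2CC[C@H](C)CCO[Si](C(C)C)(C(C)C)C(C)C | intermediate
27 | methyl (4S,5R,9R,10S,13S)-15-hydroxy-8-oxo-17-norlabdan-19-oate | O=C1CC[C@@H]2[C@](C)(CCC[C@]2(C)C(=O)OC)[C@H]1CC[C@H](C)CCO | intermediate
28 | methyl (4S,5R,9S,10R,13S)-15-hydroxylabd-8(17)-en-19-oate | C=C1CC[C@@H]2[C@](C)(CCC[C@]2(C)C(=O)OC)[C@H]1CC[C@H](C)CCO | intermediate
29 | (4S,5R,9S,10R,13S)-15-hydroxylabd-8(17)-en-19-oic acid | C=C1CC[C@@H]2[C@](C)(CCC[C@]2(C)C(=O)O)[C@H]1CC[C@H](C)CCO | intermediate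
30 | (4S,5R,9S,10R,13S)-15-acetoxylabd-8(17)-en-19-oic acid | C=C1CC[C@@H]2[C@](C)(CCC[C@]2(C)C(=O)O)[C@H]1CC[C@H](C)CCOC(C)=O | target

**Step count and risks**

Total steps: 22. Longest linear sequence: 20 (steps 1–4 and 7–22, from 1); the citronellol branch (steps 5–6) joins at step 7.

Steps most likely to fail:

1. Step 12. The α-keto mesylate may lose its C9 configuration by enolisation before ring closure, which would erode C10. The ester-bearing ortho carbon may also compete with the para carbon, or intermolecular O-alkylation may take over. The fallback replaces the enolisable electrophile by a cyclic sulfate and installs the C8 carbonyl after ring closure. Setting out from 15, the ketone would be reduced with NaBH4 to methyl 2-[(4R,7S)-3,4-dihydroxy-7-methyl-9-(triisopropylsilyloxy)nonyl]-6-(methoxymethoxy)-3-methylbenzoate F1 (C8 epimers, both usable). This would be converted with SOCl2/Et3N and then catalytic RuCl3/NaIO4 into the C8,C9-cyclic sulfate F2, and the MOM group removed with TFA to give the phenolic cyclic sulfate F3. KOtBu in dilute t-BuOH should then let the para carbon open the sulfate at C9 with inversion (the same Ar2-6 closure; attack at C8 would need the disfavoured five-membered mode) to give the potassium C8-sulfate monoester of the dienone F4. Hydrolysis with catalytic H2SO4 in wet THF would give the C8-hydroxy dienone F5, and Dess–Martin oxidation would return to the route at 19.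

2. Step 15. In the one-pot reductive alkylation the enolate may be trapped incompletely or on oxygen after ammonia removal, the ester may be over-reduced, or facial selectivity at C4 may be eroded. The fallback separates alkylation from reduction. Setting out from 21, deconjugative C4-methylation of the extended dienolate (NaH, 1.05 equiv, MeI, THF–t-BuOH) should give methyl (9R,10R,13S)-8,8-(ethylenedioxy)-4α-methyl-3-oxo-15-(triisopropylsilyloxy)-17-norlabd-5-en-19-oate F7, with the methyl again entering anti to the C10 methyl. Hydrogenation of the C5=C6 bond from the less hindered α-face (H2, Pd/C or PtO2, EtOAc) would then set the trans ring fusion and return to the route at 23.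

3. Step 8. The rate difference between the two C9 epimers may be too small with the bulky 2-substituent on the alkene, and half of a convergent intermediate is consumed in any case. The fallback sets C9 by reagent-controlled reduction instead. Setting out from 12, Dess–Martin oxidation would give the α-methylene ketone methyl 6-(methoxymethoxy)-3-methyl-2-[(7S)-7-methyl-3-methylidene-4-oxo-9-(triisopropylsilyloxy)nonyl]benzoate F6. Corey–Bakshi–Shibata reduction with the (S)-methyl oxazaborolidine and BH3·SMe2 at −40 °C (the alkenyl group acting as the large substituent) should deliver the (4R)-alcohol and return to the route at 13.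

**Further compounds**

F1 | step 12 | methyl 2-[(4R,7S)-3,4-dihydroxy-7-methyl-9-(triisopropylsilyloxy)nonyl]-6-(methoxymethoxy)-3-methylbenzoate (C8 epimers) | COCOc1ccc(C)c(CCC(O)[C@H](O)CC[C@H](C)CCO[Si](C(C)C)(C(C)C)C(C)C)c1C(=O)OC
F2 | step 12 | C8,C9-cyclic sulfate of F1 (1,3,2-dioxathiolane 2,2-dioxide, C9 R) | COCOc1ccc(C)c(CCC2OS(=O)(=O)O[C@@H]2CC[C@H](C)CCO[Si](C(C)C)(C(C)C)C(C)C)c1C(=O)OC
F3 | step 12 | phenolic cyclic sulfate (F2 without MOM) | COC(=O)c1c(O)ccc(C)c1CCC1OS(=O)(=O)O[C@@H]1CC[C@H](C)CCO[Si](C(C)C)(C(C)C)C(C)C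
F4 | step 12 | potassium C8-sulfate monoester of the ring-closed dienone | [K+].[O-]S(=O)(=O)OC1CCC2=C(C(=O)OC)C(=O)C=C[C@]2(C)[C@H]1CC[C@H](C)CCO[Si](C(C)C)(C(C)C)C(C)C
F5 | step 12 | methyl (9R,10R,13S)-8-hydroxy-3-oxo-15-(triisopropylsilyloxy)-17,18-dinorlabda-1,4-dien-19-oate (C8 epimers) | OC1CCC2=C(C(=O)OC)C(=O)C=C[C@]2(C)[C@H]1CC[C@H](C)CCO[Si](C(C)C)(C(C)C)C(C)C
F6 | step 8 | methyl 6-(methoxymethoxy)-3-methyl-2-[(7S)-7-methyl-3-methylidene-4-oxo-9-(triisopropylsilyloxy)nonyl]benzoate | COCOc1ccc(C)c(CCC(=C)C(=O)CC[C@H](C)CCO[Si](C(C)C)(C(C)C)C(C)C)c1C(=O)OC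
F7 | step 15 | methyl (9R,10R,13S)-8,8-(ethylenedioxy)-4α-methyl-3-oxo-15-(triisopropylsilyloxy)-17-norlabd-5-en-19-oate | O1CCOC12CC=C3[C@](C)(CCC(=O)[C@]3(C)C(=O)OC)[C@H]2CC[C@H](C)CCO[Si](C(C)C)(C(C)C)C(C)C
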